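Retrosynthesis: both malonate C–O bonds are cut first, giving two identical labda-7,13E-dien-15-ol units. Then follow C12–C13 (sp3–sp2 coupling), C11=C12 (methylenation), and last C5–C10 together with C8–C9.
Enabling feature: rings A and B are fused along C5–C10 and carry the adjacent stereocentres C5, C10 and C9. Ring B (C5–C10) reads as a cyclohexene made from a C5=C6–C7=C8 diene and a C9=C10 E-enal (C11 = CHO). C1–C4 of ring A is the four-carbon link from C10 to C5.
Forward: an acyclic trienal is built from isobutyronitrile, 5-iodopentyne, crotyl bromide, Me3Al and formaldehyde, and rings B and A close together in one intramolecular [4+2] step. The alkene is then moved from C6=C7 to C7=C8 via the 7-ketone and its more substituted enol triflate, the C13–C16 unit is coupled on, and malonic acid joins two halves.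
Stereochemistry: C9/C10 come from the E-enal geometry (syn-carboalumination), C5 from the formyl-endo transition state, and the absolute sense from a chiral oxazaborolidinium Lewis acid. C8 is transient. 13E comes from syn-hydrozirconation and a stereoretentive coupling.

Key step: step 7

Remark on numbering: labdane atom numbers of one target half are used for all intermediates (C17 = methyl on C8, C18/C19 = α/β methyl on C4, C20 = methyl on C10).
Assumption: the sense of induction of the oxazaborolidinium salt is taken from the formyl C–H···O binding model for enals. That model assigns the required C9-Si/C10-Re attack to the catalyst derived from (R)-diphenylprolinol. Both antipodes are on sale, so the other one would be used if the model did not hold for this β,β-disubstituted enal.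

Step 1
Reactants: 1 isobutyronitrile; 2 5-iodopent-1-yne
Product: 4 2,2-dimethylhept-6-ynenitrile, via lithiated isobutyronitrile 3 (not isolated)
Conditions: LDA (1.05 equiv), THF, −78 °C; then 2, −78 °C → rt
Reagents that add atoms: none
Why: SN2 alkylation of a nitrile-stabilised tertiary carbanion with an unhindered primary iodide is fast at low temperature, should outrun proton transfer from the alkyne C–H, and installs the quaternary C4 with both methyl groups in one operation.

Step 2
Reactants: 4 2,2-dimethylhept-6-ynenitrile
Product: 6 2,2-dimethylhept-6-ynal, via N-diisobutylaluminio aldimine 5 (not isolated)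
Conditions: DIBAL-H (1.2 equiv), CH2Cl2, −78 → 0 °C; 1 M HCl, 0 °C
Reagents that add atoms: water, O
Why: Partial reduction of a nitrile with DIBAL-H stops at the aluminium aldimine, which takes up no second hydride; mild acid then hydrolyses it to the non-enolisable aldehyde, and the terminal alkyne is not hydroaluminated below 0 °C.

Step 3
Reactants: 7 (E)-1-bromobut-2-ene
Product: 8 diethyl (E)-but-2-en-1-ylphosphonate
Conditions: P(OEt)3 (1.2 equiv), neat, 130 °C, EtBr distilled off
Reagents that add atoms: triethyl phosphite, CCOP(OCC)OCC
Why: Michaelis–Arbuzov reaction of a primary allylic bromide, in which attack by phosphorus and dealkylation by bromide leave the E alkene in place.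

Step 4
Reactants: 8 diethyl (E)-but-2-en-1-ylphosphonate; 6 2,2-dimethylhept-6-ynal
Product: 10 (7E,9E)-6,6-dimethylundeca-7,9-dien-1-yne, via lithiated phosphonate 9 (not isolated)
Conditions: 8 (1.5 equiv), n-BuLi (1.45 equiv), THF–DMPU, −78 °C; then 6, −78 °C → rt
Reagents that add atoms: none
Why: Horner–Wadsworth–Emmons olefination with an allylic phosphonate anion, which adds through its α-carbon and eliminates in the polar cosolvent from the less crowded adduct, so the bulky α-quaternary aldehyde should give C5=C6 as the E alkene and leave C7=C8 E.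

Step 5
Reactants: 10 (7E,9E)-6,6-dimethylundeca-7,9-dien-1-yne
Product: 13 (2E,8E,10E)-3,7,7-trimethyldodeca-2,8,10-trien-1-ol, via alkenyldimethylalane 11 (not isolated), via lithium alkenylalanate 12 (not isolated)
Conditions: Me3Al (2.5 equiv), Cp2ZrCl2 (20 mol %), CH2Cl2, 0 °C → rt; volatiles off; n-BuLi, hexane–THF, 0 °C; (CH2O)n, rt
Reagents that add atoms: trimethylaluminium, C[Al](C)C; formaldehyde (as paraformaldehyde), C=O
Why: Zirconium-catalysed syn-carboalumination of a terminal alkyne (Negishi carboalumination) puts methyl (C20) on the internal carbon and aluminium on the terminal carbon on the same side, and the ate complex is hydroxymethylated with retention, which fixes C9=C10 as E while the 1,2-disubstituted diene is left alone.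

Step 6
Reactants: 13 (2E,8E,10E)-3,7,7-trimethyldodeca-2,8,10-trien-1-ol
Product: 14 (2E,8E,10E)-3,7,7-trimethyldodeca-2,8,10-trienal
Conditions: MnO2 (15 equiv), CH2Cl2, rt
Reagents that add atoms: none
Why: Manganese dioxide oxidises allylic alcohols selectively under neutral conditions, so the enal should form without E/Z leakage and without touching the diene.

Step 7
Reactants: 14 (2E,8E,10E)-3,7,7-trimethyldodeca-2,8,10-trienal
Product: 15 (5S,8S,9S,10S)-drim-6-en-11-al (H-5, H-8 and H-9 α; C17, C11 and C20 β)
Conditions: (R)-o-tolyl-CBS oxazaborolidine (20 mol %), Tf2NH (17 mol %), CH2Cl2 (0.02 M), −40 → 0 °C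
Reagents that add atoms: none
Why: Proposed new method: the cationic oxazaborolidine binds the formyl oxygen of 14 on the side of the formyl hydrogen, lowers the enal LUMO and sets off a concerted but asynchronous [4+2] addition, in which bonding of C10 (enal β-carbon) to C5 (the diene terminus made nucleophilic by the C8 methyl group) runs ahead of C9–C8 bonding. The closest known reaction type is the type 1 intramolecular Diels–Alder reaction of (2E,8E,10E)-undeca-2,8,10-trienals to trans-fused octalin carbaldehydes under chiral boron Lewis acids; not yet shown is a β,β-disubstituted enal that creates a quaternary ring-fusion carbon beside a gem-dimethyl-bearing link. Ring B (C5–C6–C7–C8–C9–C10) closes as the six-membered cycloadduct through both new σ bonds, and ring A (C1–C5 and C10) closes in the fused mode as a six-membered ring when C5–C10 forms across the four-carbon link C1–C4, which sits in a chair. C9 against C10 follows from suprafacial addition to the E enal (CHO and C20 cis, both β); C5 follows from the formyl-endo transition state, in which the link leaves C10 on the exo side so that H-5 ends anti to C20 (trans fusion); C8 follows from the E geometry of C7=C8, whose outward methyl group ends cis to the formyl group (8β, erased in step 11); the absolute sense follows from the catalyst aryl group, which covers the C9-Re/C10-Si face and leaves C9-Si/C10-Re open to the diene. The step needs endo over exo selectivity and one enantioface: overlap of the diene with the Lewis-acid-bound formyl group favours endo, the C4 gem-dimethyl group raises the population of the folded conformer, only the E,E diene reaches the s-cis form, and high dilution suppresses the bimolecular reaction. The developing syn-axial C19/C20 contact in the trans transition state is the main penalty and is the reason for choosing a strong cationic Lewis acid.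

Step 8
Reactants: 15 (5S,8S,9S,10S)-drim-6-en-11-al
Product: 17 (8αH)-drimane-7α,11-diol, via 7α-boryl 11-boryloxy intermediate 16 (not isolated)
Conditions: BH3·THF (3 equiv), THF, 0 °C → rt; 3 M NaOH, 30 % H2O2, 0 °C → rt
Reagents that add atoms: hydrogen peroxide, OO
Why: Borane reduces the aldehyde and hydroborates the only alkene in the same flask (hydroboration–oxidation); boron should go to C7 from the α face because C6 is crowded by the C4 methyl groups and the β face by C17 and C20, and the C7 configuration does not matter since it is oxidised next.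

Step 9
Reactants: 17 (8αH)-drimane-7α,11-diol
Product: 18 (8αH)-7-oxodriman-11-al
Conditions: Dess–Martin periodinane (2.5 equiv), CH2Cl2, 0 °C → rt
Reagents that add atoms: none
Why: Dess–Martin oxidation converts primary and secondary alcohols alike under near-neutral conditions, so both carbonyl groups arise in one step and the equatorial C9 substituent stays in place.

Step 10
Reactants: 18 (8αH)-7-oxodriman-11-al
Product: 19 (8αH)-13,14,15,16-tetranorlabd-11-en-7-one
Conditions: MePPh3Br (1.1 equiv), KHMDS (1.05 equiv), THF, 0 °C; then 18, −78 → 0 °C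
Reagents that add atoms: methyltriphenylphosphonium bromide, C[P+](c1ccccc1)(c1ccccc1)c1ccccc1.[Br-]
Why: Wittig methylenation with one equivalent of ylide at low temperature distinguishes an aldehyde from a ketone, C9 keeps its thermodynamically preferred equatorial substituent, and any epimerisation at C8 is harmless because C8 becomes sp2 in the next step.

Step 11
Reactants: 19 (8αH)-13,14,15,16-tetranorlabd-11-en-7-one
Product: 21 13,14,15,16-tetranorlabda-7,11-dien-7-yl trifluoromethanesulfonate, via bromomagnesium C7=C8 enolate 20 (not isolated)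
Conditions: i-Pr2NMgBr (from EtMgBr, i-Pr2NH; 1.3 equiv), Et2O, 0 °C → rt, 12 h; PhNTf2 (1.3 equiv), THF, rt
Reagents that add atoms: N-phenylbis(trifluoromethanesulfonimide), O=S(=O)(N(c1ccccc1)S(=O)(=O)C(F)(F)F)C(F)(F)F
Why: Bromomagnesium diisopropylamide lets ketone enolates equilibrate to the more substituted regioisomer, here C7=C8 (a kinetic lithium amide would deprotonate C6 and lead back to C6=C7), and O-sulfonylation with N-phenyltriflimide freezes this regiochemistry as the enol triflate.

Step 12
Reactants: 21 13,14,15,16-tetranorlabda-7,11-dien-7-yl trifluoromethanesulfonate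
Product: 22 13,14,15,16-tetranorlabda-7,11-diene
Conditions: Pd(OAc)2 (5 mol %), PPh3 (10 mol %), HCO2H (2 equiv), n-Bu3N (3 equiv), DMF, 60 °C
Reagents that add atoms: none
Why: Palladium-catalysed formate hydrogenolysis of an enol triflate (oxidative addition, decarboxylation of formate, reductive elimination) replaces OTf by H at C7 with the alkene held at C7=C8, and the short-lived alkenylpalladium hydride should leave the vinyl group and the doubly allylic C9–H alone.

Step 13
Reactants: 23 but-2-yn-1-ol
Product: 26 (E)-3-iodobut-2-en-1-ol, via aluminium but-2-ynoxide 24 (not isolated), via alkenylzirconocene chloride 25 (not isolated)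
Conditions: i-Bu2AlH (1.0 equiv), THF, 0 °C; Cp2ZrCl2 (1.3 equiv)/i-Bu2AlH (1.3 equiv), THF, 0 °C → rt; I2, −78 °C; 1 M HCl
Reagents that add atoms: iodine, II
Why: Hydrozirconation of the aluminium-masked propargylic alcohol is a syn addition that places zirconium on the methyl-bearing carbon, and iodinolysis goes with retention, which gives the iodide with I trans to CH2OH.

Step 14
Reactants: 22 13,14,15,16-tetranorlabda-7,11-diene; 26 (E)-3-iodobut-2-en-1-ol
Product: 28 labda-7,13E-dien-15-ol, via B-alkyl-9-BBN 27 (not isolated)
Conditions: 9-BBN (1.2 equiv), THF, rt → 40 °C; then 26 (1.1 equiv), PdCl2(dppf) (5 mol %), 3 M aq NaOH, THF, 50 °C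
Reagents that add atoms: none
Why: 9-BBN hydroborates the monosubstituted C11=C12 alkene at C12 far faster than the trisubstituted C7=C8 alkene, and the B-alkyl Suzuki–Miyaura coupling forms C12–C13 with retention of the iodide geometry and tolerates the free hydroxyl group in aqueous base, so 13E is carried over.

Step 15
Reactants: 28 labda-7,13E-dien-15-ol (2.05 equiv); 29 malonic acid
Product: 30 bis(labda-7,13E-dien-15-yl) malonate (CNP0113044.1)
Conditions: DCC (2.2 equiv), DMAP (10 mol %), CH2Cl2, 0 °C → rt
Reagents that add atoms: none
Why: Steglich esterification acylates the primary allylic alcohol at both carboxyl groups of malonic acid under neutral conditions that neither ionise the allylic C–O bond nor move an alkene, no stereocentre is touched, and any residual minor enantiomer is diverted statistically into the separable heterochiral diester.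

Compound list
1 | isobutyronitrile | CC(C)C#N | starting material
2 | 5-iodopent-1-yne | C#CCCCI | starting material
3 | lithiated isobutyronitrile | [Li+].C[C-](C)C#N | intermediate
4 | 2,2-dimethylhept-6-ynenitrile | C#CCCCC(C)(C)C#N | intermediate
5 | N-(diisobutylaluminio)-2,2-dimethylhept-6-yn-1-imine | C#CCCCC(C)(C)C=N[Al](CC(C)C)CC(C)C | intermediate
6 | 2,2-dimethylhept-6-ynal | C#CCCCC(C)(C)C=O | intermediate
7 | (E)-1-bromobut-2-ene | C/C=C/CBr | starting material
8 | diethyl (E)-but-2-en-1-ylphosphonate | C/C=C/CP(=O)(OCC)OCC | intermediate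
9 | lithiated diethyl (E)-but-2-en-1-ylphosphonate | [Li+].CCOP(=O)(OCC)[CH-]/C=C/C | intermediate
10 | (7E,9E)-6,6-dimethylundeca-7,9-dien-1-yne | C#CCCCC(C)(C)/C=C/C=C/C | intermediate
11 | dimethyl[(1E,7E,9E)-2,6,6-trimethylundeca-1,7,9-trien-1-yl]alane | C[Al](C)/C=C(\C)CCCC(C)(C)/C=C/C=C/C | intermediate
12 | lithium butyl(dimethyl)[(1E,7E,9E)-2,6,6-trimethylundeca-1,7,9-trien-1-yl]alanate | [Li+].CCCC[Al-](C)(C)/C=C(\C)CCCC(C)(C)/C=C/C=C/C | intermediate
13 | (2E,8E,10E)-3,7,7-trimethyldodeca-2,8,10-trien-1-ol | OC/C=C(\C)CCCC(C)(C)/C=C/C=C/C | intermediate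
14 | (2E,8E,10E)-3,7,7-trimethyldodeca-2,8,10-trienal | O=C/C=C(\C)CCCC(C)(C)/C=C/C=C/C | intermediate
15 | (5S,8S,9S,10S)-drim-6-en-11-al | C[C@H]1C=C[C@H]2C(C)(C)CCC[C@]2(C)[C@H]1C=O | intermediate
16 | 7α-boryl-11-boryloxy-(8αH)-drimane (idealised monomer) | C[C@H]1[C@H](B)C[C@H]2C(C)(C)CCC[C@]2(C)[C@H]1COB | intermediate
17 | (8αH)-drimane-7α,11-diol | C[C@H]1[C@H](O)C[C@H]2C(C)(C)CCC[C@]2(C)[C@H]1CO | intermediate
18 | (8αH)-7-oxodriman-11-al | C[C@H]1C(=O)C[C@H]2C(C)(C)CCC[C@]2(C)[C@H]1C=O | intermediate
19 | (8αH)-13,14,15,16-tetranorlabd-11-en-7-one | C[C@H]1C(=O)C[C@H]2C(C)(C)CCC[C@]2(C)[C@H]1C=C | intermediate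
20 | bromomagnesium 13,14,15,16-tetranorlabda-7,11-dien-7-olate | CC1=C(O[Mg]Br)C[C@H]2C(C)(C)CCC[C@]2(C)[C@H]1C=C | intermediate
21 | 13,14,15,16-tetranorlabda-7,11-dien-7-yl trifluoromethanesulfonate | CC1=C(OS(=O)(=O)C(F)(F)F)C[C@H]2C(C)(C)CCC[C@]2(C)[C@H]1C=C | intermediate
22 | 13,14,15,16-tetranorlabda-7,11-diene (5α-H, 9α-H, 10β-CH3) | CC1=CC[C@H]2C(C)(C)CCC[C@]2(C)[C@H]1C=C | intermediate
23 | but-2-yn-1-ol | CC#CCO | starting material
24 | diisobutylaluminium but-2-yn-1-olate | CC#CCO[Al](CC(C)C)CC(C)C | intermediate
25 | (E)-alkenylzirconocene chloride of 24 (Cp drawn η1) | C/C(=C\CO[Al](CC(C)C)CC(C)C)[Zr](Cl)(C1C=CC=C1)C1C=CC=C1 | intermediate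
26 | (E)-3-iodobut-2-en-1-ol | C/C(I)=C\CO | intermediate
27 | 12-(9-borabicyclo[3.3.1]nonan-9-yl)-13,14,15,16-tetranorlabd-7-ene | CC1=CC[C@H]2C(C)(C)CCC[C@]2(C)[C@H]1CCB1C2CCCC1CCC2 | intermediate
28 | labda-7,13E-dien-15-ol | CC1=CC[C@H]2C(C)(C)CCC[C@]2(C)[C@H]1CC/C(C)=C/CO | intermediate
29 | malonic acid | OC(=O)CC(=O)O | starting material
30 | bis(labda-7,13E-dien-15-yl) malonate | CC1=CC[C@H]2C(C)(C)CCC[C@]2(C)[C@H]1CC/C(C)=C/COC(=O)CC(=O)OC/C=C(\C)CC[C@H]1C(C)=CC[C@H]2C(C)(C)CCC[C@]12C | target

Total step count: 15. Longest linear sequence: 13 steps (1, 2, 4–12, 14, 15). Steps 3 and 13 are side branches.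

Steps most likely to fail

Step 7. The β-methyl group C20 crowds the catalyst pocket. Turnover may therefore be slow, enantiofacial discrimination poor, the bound enal may lose its E geometry, and endo selectivity may erode through the C19/C20 contact.
- The fallback sets out from 14 and returns at 17, using known chemistry only.
- 14 would be cyclised with a stoichiometric achiral promoter (Me2AlCl, CH2Cl2, −78 → −20 °C), an established way from 2,8,10-trienals to trans-fused octalin carbaldehydes, to give racemic drim-6-en-11-al F1.
- NaBH4 in MeOH would give racemic drim-6-en-11-ol F2.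
- Acylation with (1S)-camphanic chloride (pyridine, DMAP) would give the camphanate of the (5S,8S,9S,10S) alcohol F3 beside the camphanate of the (5R,8R,9R,10R) alcohol F4. These would be parted by crystallisation or chromatography and assigned by X-ray analysis.
- KOH in MeOH would release (5S,8S,9S,10S)-drim-6-en-11-ol F5 from F3, and BH3·THF followed by NaOH/H2O2 would turn F5 into 17.

Step 11. Enolate equilibration may stop short or settle on the C6 side, because the C7=C8 enolate carries C17 next to the C9 vinyl group. Triflation would then fix the wrong regioisomer, and reduction would lead back to a C6=C7 alkene.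
- The fallback sets out from 19 and returns at 22, replacing enolate chemistry by a stereoelectronically guided elimination.
- NaOMe in MeOH would equilibrate C8 to the equatorial methyl epimer, (8βH)-13,14,15,16-tetranorlabd-11-en-7-one F6.
- L-Selectride (THF, −78 °C) would attack from the equatorial side to give the axial alcohol (8βH)-13,14,15,16-tetranorlabd-11-en-7α-ol F7.
- MsCl/Et3N would give its methanesulfonate F8.
- DBU in toluene at reflux would bring about anti-periplanar E2 loss of the axial 7α leaving group with the now axial H-8β, in the direction of the more substituted alkene, to give 22.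

Step 10. Chemoselectivity may be lost, since the C11 aldehyde sits between C10 and the methyl-bearing C8 and is itself hindered. The ylide may then attack the C7 ketone or act as a base and start aldol reactions of the 1,4-dicarbonyl compound.
- The fallback sets out from 17 and returns at 19, and avoids having both carbonyl groups present at once.
- TEMPO (cat.)/PhI(OAc)2 in CH2Cl2 would oxidise only the primary alcohol to 7α-hydroxy-(8αH)-driman-11-al F9. The trans relation of the 7α-hydroxyl and the 9β-formyl group keeps this from closing to a lactol.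
- Excess Ph3P=CH2 would give (8αH)-13,14,15,16-tetranorlabd-11-en-7α-ol F10.
- Dess–Martin oxidation of F10 would give 19.

Further compounds
F1 | step 7 | racemic drim-6-en-11-al (both enantiomers) | C[C@H]1C=C[C@H]2C(C)(C)CCC[C@]2(C)[C@H]1C=O.C[C@@H]1C=C[C@@H]2C(C)(C)CCC[C@@]2(C)[C@@H]1C=O
F2 | step 7 | racemic drim-6-en-11-ol (both enantiomers) | C[C@H]1C=C[C@H]2C(C)(C)CCC[C@]2(C)[C@H]1CO.C[C@@H]1C=C[C@@H]2C(C)(C)CCC[C@@]2(C)[C@@H]1CO
F3 | step 7 | (5S,8S,9S,10S)-drim-6-en-11-yl (1S)-camphanate | C[C@H]1C=C[C@H]2C(C)(C)CCC[C@]2(C)[C@H]1COC(=O)[C@@]12CC[C@@](C)(C(=O)O1)C2(C)C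
F4 | step 7 | (5R,8R,9R,10R)-drim-6-en-11-yl (1S)-camphanate | C[C@@H]1C=C[C@@H]2C(C)(C)CCC[C@@]2(C)[C@@H]1COC(=O)[C@@]12CC[C@@](C)(C(=O)O1)C2(C)C
F5 | step 7 | (5S,8S,9S,10S)-drim-6-en-11-ol | C[C@H]1C=C[C@H]2C(C)(C)CCC[C@]2(C)[C@H]1CO
F6 | step 11 | (8βH)-13,14,15,16-tetranorlabd-11-en-7-one | C[C@@H]1C(=O)C[C@H]2C(C)(C)CCC[C@]2(C)[C@H]1C=C
F7 | step 11 | (8βH)-13,14,15,16-tetranorlabd-11-en-7α-ol | C[C@@H]1[C@H](O)C[C@H]2C(C)(C)CCC[C@]2(C)[C@H]1C=C
F8 | step 11 | (8βH)-13,14,15,16-tetranorlabd-11-en-7α-yl methanesulfonate | C[C@@H]1[C@H](OS(C)(=O)=O)C[C@H]2C(C)(C)CCC[C@]2(C)[C@H]1C=C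
F9 | step 10 | 7α-hydroxy-(8αH)-driman-11-al | C[C@H]1[C@H](O)C[C@H]2C(C)(C)CCC[C@]2(C)[C@H]1C=O
F10 | step 10 | (8αH)-13,14,15,16-tetranorlabd-11-en-7α-ol | C[C@H]1[C@H](O)C[C@H]2C(C)(C)CCC[C@]2(C)[C@H]1C=C
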